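The easy step came first: the beta run had the charge of the epsilon run, so I could read it along the epsilon readings, and the epsilon run stood at 20.3% of its L at 8.0 min. L is consumed and not made, so this share was my ceiling for the beta run at 16 min.

| setting | epsilon | theta | eta | delta | beta |
|---|---|---|---|---|---|
| L | 0.800 M | 0.480 M | 0.800 M | 1.20 M | 0.800 M |
| Z | 1.60 M | 1.28 M | 2.40 M | 1.60 M | 1.60 M |
| X | 0.0160 M | 0.0160 M | 0.0160 M | 0.0160 M | 0.0160 M |
| time |  |  |  |  | 16 min |

- epsilon run (time / min: [L] / M): 0.29: 0.7652; 0.87: 0.6795; 1.7: 0.5803; 2.6: 0.4821; 3.8: 0.3729; 5.0: 0.2878; 6.5: 0.2071; 8.0: 0.1627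
- theta run (time / min: [L] / M): 0.29: 0.4493; 0.87: 0.3941; 1.7: 0.3220; 2.6: 0.2532; 3.8: 0.1814; 5.0: 0.1266; 6.5: 0.0856; 8.0: 0.0584
- eta run (time / min: [L] / M): 0.29: 0.7576; 0.87: 0.6682; 1.7: 0.5527; 2.6: 0.4450; 3.8: 0.3329; 5.0: 0.2482; 6.5: 0.1811; 8.0: 0.1371
- delta run (time / min: [L] / M): 0.29: 1.1579; 0.87: 1.0671; 1.7: 0.9439; 2.6: 0.8247; 3.8: 0.6858; 5.0: 0.5695; 6.5: 0.4569; 8.0: 0.3696

(standard deviation of a reading: 0.002 M)

- the power of [L] that the first rate follows, about the charge of the epsilon run; measure it at two percent of L made into E (one fixed amount of E, the same in the runs compared)
- the power of [Z] that the first rate follows, about the charge of the epsilon run; measure it at two percent of L made into E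
- L in the beta run at 16 min, as a share of the L charged

- Overall: L + Z -> E, with X as catalyst.
- Constant volume, constant temperature.
- What is held in complexes is read along with the free species.
- An order is taken over about fifteen percent of the charge, up and down.

To tighten that ceiling, I looked for something nearly constant to freeze. I took the tail constant, the fraction of the L present that is lost per minute over the last interval of the epsilon run, 0.161 min⁻¹. Over the interval before, it had read 0.219 min⁻¹, so the last reading was lower. If it went on falling, freezing it overstated the later loss, so on that assumption it gave my lower bound, 5.62% of the charge.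

For the upper bound I assumed that the constant kept shrinking, interval after interval, by the ratio just read, 0.733, which was an estimate from two scattered readings and no proof. Summing the losses of that shrinking series up to 16 min gave 11.9% of the charge, more than the lower bound. I committed to that bracket.

The forecast gave 0.4 for L, 0.3 for Z and 6% for the beta run, which lies inside the bracket, and it read the late runs thus: “That suggests product inhibition”.

The flask gave orders of 0.39 in L and 0.33 in Z, and in the beta run at 16 min it held 9.37% of the L charged, which also lies inside the bracket.

    X + L → XL (30.42 M⁻¹ min⁻¹)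
    XL + Z → Ju (44.70 M⁻¹ min⁻¹)
    Ju → E + X (312.6 min⁻¹)
    2 Z ⇌ Z2, settled at all times (5.460 M⁻¹)
    X + E → Wa + E (0.3786 M⁻¹ min⁻¹)

Taking the beta run from the epsilon reading at 8.0 min to 16 min, the tail constant averaged 0.0968 min⁻¹, lower than the 0.161 min⁻¹ read before, because X passes into Wa while E is present. This is catalyst deactivation: the beta run without that step keeps 0.318% of its L, against 9.37%. In the delta run the constant between the quarter and half times was 0.153 min⁻¹, and its tail constant read lower, at 0.141 min⁻¹.

The data are simulated for substances that don't exist; the scatter is artificial.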